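**Plan**
- Target: (2S,3R,4R)-oxolane with a 3,4-dimethoxyphenyl group on C2, CH2OH on C3 (trans to the aryl group) and a 4-hydroxy-3-methoxybenzyl group on C4 (cis to CH2OH).
- Cuts, in retrosynthetic order: C3–CH2OH goes back to a carboxyl carbon; the aryl–CH2 bond of the benzyl arm goes back to an aldehyde carbon plus a guaiacyl Grignard reagent; acid and aldehyde are tied up as a lactone acetal; last, C2–C3 and C4–C5 are cut together.
- Enabling feature: O1 with its neighbours C2 (aryl-bearing) and C5 (CH2) is a C–O–C three-atom unit bridging the cis C3–C4 pair, so the oxolane is a carbonyl ylide laid across the C=C of a butenolide.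
- Forward: the lactone ring comes from a furanone, the oxolane ring closes onto it in one [3+2] step, then the lactone is unlocked by acetal hydrolysis, aryl addition, hydrogenolysis and acid reduction.
- Stereochemistry: the acetal carbon of the menthyloxy butenolide (from (+)-menthol, fixed by crystallization) directs the ylide to one face and sets C4; suprafacial addition sets C3 cis to C4; exo placement of the aryl group sets C2; no later step touches these centres.

Key step: step 5

Remarks on the chemistry:
- Bicyclic compounds are numbered as 3,7-dioxabicyclo[3.3.0]octan-2-ones: C1 is the ring-fusion carbon next to C2 (C=O), then O3, C4, C5 (ring fusion), C6 (CH2), O7, C8 (CHAr).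
- The lactol carbon of 12 and the carbinol or benzylic carbon of 15, 16 and 17 are left undefined; step 8 removes that centre.
- 1-(Benzyloxy)-4-bromo-2-methoxybenzene is assumed to be purchasable.

**Step 1**
Reactants: 1 veratraldehyde (3,4-dimethoxybenzaldehyde); 2 (trimethylsilyl)methanol
Product: 3 3,4-dimethoxybenzaldehyde bis[(trimethylsilyl)methyl] acetal
Conditions: 2 (2.2 equiv), TsOH·H2O (cat.), cyclohexane, Dean–Stark, reflux
Reagents that add atoms: none
Why: Acid-catalysed acetalization with azeotropic removal of water should give the symmetrical acetal, so that the next step can lose only one kind of alkoxy group.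

**Step 2**
Reactants: 3 3,4-dimethoxybenzaldehyde bis[(trimethylsilyl)methyl] acetal
Product: 4 chloro(3,4-dimethoxyphenyl)methyl (trimethylsilyl)methyl ether (racemic)
Conditions: AcCl (1.05 equiv), SOCl2 (cat.), CH2Cl2, 0 °C to rt; volatiles removed in vacuo, crude product used at once
Reagents that add atoms: acetyl chloride, CC(=O)Cl
Why: Acetal-to-alpha-chloro ether exchange with an acyl chloride is a standard reaction of benzaldehyde acetals, and the electron-rich ring should speed the ionization that exchanges one alkoxy group for chloride.

**Step 3**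
Reactants: 5 furfural
Product: 7 5-hydroxyfuran-2(5H)-one (racemic), via furfural endoperoxide 6 (not isolated)
Conditions: O2, hν (visible), methylene blue (cat.), MeOH, rt
Reagents that add atoms: oxygen, O=O
Why: Dye-sensitized photo-oxygenation should add singlet oxygen across C2/C5 of the furan ([4+2]), and methanolysis of the formyl endoperoxide then expels the formyl carbon as methyl formate to leave the hydroxybutenolide.

**Step 4**
Reactants: 7 5-hydroxyfuran-2(5H)-one; 8 (+)-menthol
Product: 9 (5S)-5-[(1S,2R,5S)-menthyloxy]furan-2(5H)-one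
Conditions: TsOH·H2O (cat.), toluene, Dean–Stark, reflux; crystallization from petroleum ether; mother liquor re-equilibrated with acid and crystallized again
Reagents that add atoms: none
Why: Acid-catalysed acetalization of the pseudo-acid gives both C5 epimers, which interconvert under acid, and the (5S) epimer of the d-menthyl series should be removed by crystallization (crystallization-driven epimer enrichment), which fixes the acetal centre.

**Step 5**
Reactants: 4 chloro(3,4-dimethoxyphenyl)methyl (trimethylsilyl)methyl ether; 9 (5S)-5-[(1S,2R,5S)-menthyloxy]furan-2(5H)-one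
Product: 11 (1S,4S,5R,8S)-8-(3,4-dimethoxyphenyl)-4-[(1S,2R,5S)-menthyloxy]-3,7-dioxabicyclo[3.3.0]octan-2-one, via carbonyl ylide 10 (not isolated)
Conditions: CsF (dried, 3 equiv), MeCN, rt; 4 (2 equiv) added slowly
Reagents that add atoms: none
Why: Fluoride attacks silicon while chloride leaves the benzylic carbon (1,3-elimination), releasing the non-stabilized carbonyl ylide ArCH=O(+)–CH2(−), which should add across C3=C4 of the butenolide in a concerted suprafacial 1,3-dipolar [3+2] cycloaddition. The closest known reactions are the cycloadditions of fluoride-generated carbonyl ylides to electron-poor alkenes and the face-selective dipolar additions to 5-menthyloxyfuranones. The oxolane ring closes by this bimolecular [3+2] addition, with C8–C1 and C6–C5 formed in the same event, which makes the ring fusion necessarily cis. C5 is set by approach anti to the menthyloxy group on C4, C1 is tied to C5 by the suprafacial addition, and C8 is set by the aryl group pointing away from the lactone ring (exo, convex face). The step needs regio-, face- and exo-selectivity. The electron-rich veratryl group holds the positive end at the benzylic carbon so that the CH2 terminus bonds to the beta carbon, the acetal stereocentre shields one face, and the folded shape of the forming bicycle disfavours the endo aryl arrangement.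

**Step 6**
Reactants: 11 cycloadduct (menthyloxy lactone acetal)
Product: 12 (1S,5R,8S)-8-(3,4-dimethoxyphenyl)-4-hydroxy-3,7-dioxabicyclo[3.3.0]octan-2-one (lactol, mixture at C4)
Conditions: 1 M aq. HCl, THF, 50 °C
Reagents that add atoms: water, O
Why: Acid hydrolysis of the pseudo-ester acetal should release (+)-menthol and leave the aldehyde masked as the cis-fused lactol, so neither ring-fusion centre is exposed to enolization.

**Step 7**
Reactants: 12 lactol; 13 1-(benzyloxy)-4-bromo-2-methoxybenzene
Product: 16 (1S,5R,8S)-4-[4-(benzyloxy)-3-methoxyphenyl]-8-(3,4-dimethoxyphenyl)-3,7-dioxabicyclo[3.3.0]octan-2-one (mixture at C4), via arylmagnesium bromide 14 (not isolated), via hydroxy acid 15 (not isolated)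
Conditions: 13, Mg, THF, reflux; resulting 14 (3 equiv) added to 12, THF, −78 to 0 °C; then 1 M aq. HCl, rt
Reagents that add atoms: none
Why: Grignard addition to a lactol (pseudo-acid): the first equivalent deprotonates the lactol, which opens to the carboxylate aldehyde, the second adds to the aldehyde faster than it enolizes at low temperature, and acid work-up relactonizes the gamma-hydroxy acid; the new carbinol centre is uncontrolled and is removed in step 8.

**Step 8**
Reactants: 16 benzylic lactone
Product: 18 (2S,3S,4R)-2-(3,4-dimethoxyphenyl)-4-(4-hydroxy-3-methoxybenzyl)oxolane-3-carboxylic acid, via phenol lactone 17 (not isolated)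
Conditions: H2 (1 atm), 10% Pd/C, EtOAc–AcOH, rt; stopped when the lactone is consumed
Reagents that add atoms: none
Why: Catalytic hydrogenolysis should first remove the O-benzyl group and then cleave the benzylic C–O bond of the lactone, since a benzylic acyloxy group para to a free phenol is far more labile than the benzylic dialkyl ether of the oxolane; no stereocentre of the ring is involved.

**Step 9**
Reactants: 18 oxolane carboxylic acid
Product: 19 (2S,3R,4R)-2-(3,4-dimethoxyphenyl)-3-(hydroxymethyl)-4-(4-hydroxy-3-methoxybenzyl)oxolane (target)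
Conditions: BH3·THF (excess), THF, 0 °C to rt; then MeOH
Reagents that add atoms: none
Why: Borane reduction of a carboxylic acid to the primary alcohol is chemoselective, tolerates the phenol (as its borate) and the cyclic ether, and does not epimerize the alpha carbon.

**Compound list**
1 | veratraldehyde (3,4-dimethoxybenzaldehyde) | COc1ccc(C=O)cc1OC | starting material
2 | (trimethylsilyl)methanol | C[Si](C)(C)CO | starting material
3 | 3,4-dimethoxybenzaldehyde bis[(trimethylsilyl)methyl] acetal | COc1ccc(C(OC[Si](C)(C)C)OC[Si](C)(C)C)cc1OC | intermediate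
4 | chloro(3,4-dimethoxyphenyl)methyl (trimethylsilyl)methyl ether, racemic | COc1ccc(C(Cl)OC[Si](C)(C)C)cc1OC | intermediate
5 | furfural | O=Cc1ccco1 | starting material
6 | furfural endoperoxide (2,3,7-trioxabicyclo[2.2.1]hept-5-ene-1-carbaldehyde), not isolated | O=CC12C=CC(OO1)O2 | intermediate
7 | 5-hydroxyfuran-2(5H)-one, racemic | O=C1C=CC(O)O1 | intermediate
8 | (+)-menthol, (1S,2R,5S) | CC(C)[C@H]1CC[C@H](C)C[C@@H]1O | starting material
9 | (5S)-5-[(1S,2R,5S)-menthyloxy]furan-2(5H)-one | O=C1C=C[C@@H](O[C@H]2C[C@@H](C)CC[C@@H]2C(C)C)O1 | intermediate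
10 | carbonyl ylide, (3,4-dimethoxybenzylidene)(methylide)oxonium, not isolated | COc1ccc(C=[O+][CH2-])cc1OC | intermediate
11 | (1S,4S,5R,8S)-8-(3,4-dimethoxyphenyl)-4-[(1S,2R,5S)-menthyloxy]-3,7-dioxabicyclo[3.3.0]octan-2-one | [C@@H]1(O[C@H]2C[C@@H](C)CC[C@@H]2C(C)C)[C@H]3CO[C@H](c4ccc(OC)c(OC)c4)[C@H]3C(=O)O1 | intermediate
12 | (1S,5R,8S)-8-(3,4-dimethoxyphenyl)-4-hydroxy-3,7-dioxabicyclo[3.3.0]octan-2-one, mixture at C4 | OC1[C@H]2CO[C@H](c3ccc(OC)c(OC)c3)[C@H]2C(=O)O1 | intermediate
13 | 1-(benzyloxy)-4-bromo-2-methoxybenzene | COc1cc(Br)ccc1OCc1ccccc1 | starting material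
14 | [4-(benzyloxy)-3-methoxyphenyl]magnesium bromide, not isolated | COc1cc([Mg]Br)ccc1OCc1ccccc1 | intermediate
15 | (2S,3S,4R)-4-{[4-(benzyloxy)-3-methoxyphenyl](hydroxy)methyl}-2-(3,4-dimethoxyphenyl)oxolane-3-carboxylic acid, mixture at the carbinol carbon, not isolated | OC(c1ccc(OCc2ccccc2)c(OC)c1)[C@H]1CO[C@H](c2ccc(OC)c(OC)c2)[C@H]1C(=O)O | intermediate
16 | (1S,5R,8S)-4-[4-(benzyloxy)-3-methoxyphenyl]-8-(3,4-dimethoxyphenyl)-3,7-dioxabicyclo[3.3.0]octan-2-one, mixture at C4 | C1(c2ccc(OCc3ccccc3)c(OC)c2)[C@H]2CO[C@H](c3ccc(OC)c(OC)c3)[C@H]2C(=O)O1 | intermediate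
17 | (1S,5R,8S)-8-(3,4-dimethoxyphenyl)-4-(4-hydroxy-3-methoxyphenyl)-3,7-dioxabicyclo[3.3.0]octan-2-one, mixture at C4, not isolated | C1(c2ccc(O)c(OC)c2)[C@H]2CO[C@H](c3ccc(OC)c(OC)c3)[C@H]2C(=O)O1 | intermediate
18 | (2S,3S,4R)-2-(3,4-dimethoxyphenyl)-4-(4-hydroxy-3-methoxybenzyl)oxolane-3-carboxylic acid | COc1cc(C[C@H]2CO[C@H](c3ccc(OC)c(OC)c3)[C@H]2C(O)=O)ccc1O | intermediate
19 | (2S,3R,4R)-2-(3,4-dimethoxyphenyl)-3-(hydroxymethyl)-4-(4-hydroxy-3-methoxybenzyl)oxolane | COc1cc(C[C@H]2CO[C@H](c3ccc(OC)c(OC)c3)[C@H]2CO)ccc1O | target

**Count**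
Total steps: 9. Longest linear sequence: 7 steps (steps 3, 4, 5, 6, 7, 8, 9 from furfural; equally steps 1, 2, 5, 6, 7, 8, 9 from veratraldehyde).

**Steps most likely to fail**

Step 5. The dipole may add with the reverse orientation or with poor face or exo/endo discrimination. The very labile chloro ether may also ionize and self-condense before the ylide forms. The fallback builds the same oxolane stepwise with unambiguous regiochemistry, setting out from 9 and returning at 11.
- Benzophenone-sensitized photoaddition of methanol to 9 (hν 350 nm, MeOH) should deliver the hydroxymethyl radical to the beta carbon anti to the menthyloxy group and give (4R,5S)-4-(hydroxymethyl)-5-[(1S,2R,5S)-menthyloxy]dihydrofuran-2(3H)-one F1.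
- Veratraldehyde 1 is converted with HC(OMe)3 and TsOH·H2O in MeOH into 3,4-dimethoxybenzaldehyde dimethyl acetal F2.
- Acetal exchange of F1 with F2 (pyridinium p-toluenesulfonate, toluene, methanol distilled off) gives the mixed methyl acetal F3.
- Enolization and silylation (LiN(iPr)2, Me3SiCl, THF, −78 °C) give the silyl ketene acetal F4.
- Me3SiOTf in CH2Cl2 at −78 °C then ionizes the benzylic acetal, and the ketene acetal closes onto the oxocarbenium ion (intramolecular Mukaiyama aldol-type addition to an acetal). This closure can only give the cis-fused bicycle and should place the aryl group on the convex face, giving 11.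

Step 8. Over-reduction may occur, with the benzylic C–O bond of the oxolane cleaved along with that of the lactone. The fallback sets out from 16 and returns at 18.
- A short hydrogenolysis under neutral conditions (H2, 10% Pd/C, EtOAc, no acid) removes only the O-benzyl group and gives the phenol lactone 17, which is isolated.
- Treatment of 17 with excess NaBH4 in aq. NaOH–THF (0 to 50 °C) forms the phenoxide, which expels the carboxylate by 1,6-elimination to give the quinone methide F5.
- Hydride adds to F5 in 1,6-fashion at once to give 18.
- Only the benzylic carbon para to the free phenol can react this way, so the veratryl ether of the oxolane is untouched.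
- Excess hydride is needed so that F5 is reduced before it can tautomerize.

Step 7. The basic Grignard reagent may enolize the transient aldehyde, epimerizing the ring carbon next to it from cis to trans, or may attack the lactone carbonyl. The fallback sets out from 12 and returns at 16 by way of 15.
- [4-(Benzyloxy)-3-methoxyphenyl]boronic acid (COc1cc(B(O)O)ccc1OCc1ccccc1) is added to the lactol with [RhCl(cod)]2 as catalyst (cod = 1,5-cyclooctadiene; monovalent rhodium) and KOH (cat.) in dioxane–H2O at 60 °C, then acidified.
- This is the rhodium-catalysed 1,2-addition of arylboronic acids to aldehydes, which runs through an aryl–rhodium species under nearly neutral conditions rather than a stoichiometric strong base.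
- It makes no compound outside the list (F0).

**Further compounds**
F1 | step 5 | (4R,5S)-4-(hydroxymethyl)-5-[(1S,2R,5S)-menthyloxy]dihydrofuran-2(3H)-one | [C@@H]1(O[C@H]2C[C@@H](C)CC[C@@H]2C(C)C)[C@@H](CO)CC(=O)O1
F2 | step 5 | 3,4-dimethoxybenzaldehyde dimethyl acetal | COc1ccc(C(OC)OC)cc1OC
F3 | step 5 | (4R,5S)-4-{[(3,4-dimethoxyphenyl)(methoxy)methoxy]methyl}-5-[(1S,2R,5S)-menthyloxy]dihydrofuran-2(3H)-one, mixture at the acetal carbon | [C@@H]1(O[C@H]2C[C@@H](C)CC[C@@H]2C(C)C)[C@@H](COC(OC)c2ccc(OC)c(OC)c2)CC(=O)O1
F4 | step 5 | trimethylsilyl ketene acetal of F3 (2-menthyloxy-3-substituted 5-(trimethylsilyloxy)-2,3-dihydrofuran) | [C@@H]1(O[C@H]2C[C@@H](C)CC[C@@H]2C(C)C)[C@@H](COC(OC)c2ccc(OC)c(OC)c2)C=C(O[Si](C)(C)C)O1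
F5 | step 8 | (2S,3S,4R)-2-(3,4-dimethoxyphenyl)-4-[(3-methoxy-4-oxocyclohexa-2,5-dien-1-ylidene)methyl]oxolane-3-carboxylic acid (quinone methide) | COC1=CC(=C[C@H]2CO[C@H](c3ccc(OC)c(OC)c3)[C@H]2C(O)=O)C=CC1=O
F0 | step 7 | none | none
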